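## The problem

Germacrane numbering is used throughout: C1 ketone, C2=C3 enol ether, C4 (C15 methyl), C5, C6 (lactone oxygen), C7, C8 (ester oxygen), C9, C10 (C14 methyl, ring oxygen), C11=C13 methylene, C12 lactone carbonyl.

The target 38 is a germacranolide whose ten-membered carbocycle C1–C10 is bridged twice. An oxygen joins C3 and C10, so that O, C3, C2, C1 and C10 form a 3(2H)-furanone. C6 and C7 carry a cis-fused α-methylene-γ-butyrolactone, and O8 is acylated by (2S)-2,3-dihydroxy-2-methylpropanoic acid.

Six stereocentres have to be set: C4, C6, C7, C8, the fully substituted C10 and C2′ of the ester. C6, C7 and C8 are contiguous and can control one another in an open chain (aldol, then 1,3-induction from O8). C10 and C2′ are isolated tertiary carbinol centres and are best bought. C4 has no neighbour in the chain but lies one carbon from C6 on the ring, so it is best set after ring closure.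

The methylene lactone is a Michael acceptor, and the furanone is a vinylogous ester whose C4–H is acidic. The 8-acyloxy group can migrate or eliminate. Strong base therefore has to be kept away from late intermediates.

The feature that opens the ring closure is the C3–C4 bond. It joins the future enol ether carbon to the methyl-bearing C4, so a C4≡C5 alkyne and a C3 aldehyde map onto C3(O)–C4(Me)=C5. Reductive coupling there closes the ten-membered ring, delivers the C3 oxygen for the furanone and leaves an alkene whose hydrogenation creates C4.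

## Retrosynthesis

**38 from 36.** The O10–C3 enol ether bond (with C2=C3) and the O6–C12 lactone bond are cut, and all masking groups are put back: C1 dioxolane, C10 triethylsilyl ether, C6 tert-butyldimethylsilyl ether, side-chain acetonide. Both bridging rings close under acid from keto acid 36, and every protecting group falls to aqueous acid or fluoride. The strained, base-sensitive bicycle then appears only in the last flask. The forward step must free O10 and O6, hydrolyse the β-keto ketal and dehydrate, in one operation.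

**36 from 32.** The C11=C13 bond is cut to formaldehyde, and C12 and C3 are taken back to an acetal and a carbinol. The usual alternative, methylenation of a lactone enolate, would need a lithium amide on a compound with an acidic C4–H and a furanone. Amine-catalysed methylenation of the C12 aldehyde, then Pinnick oxidation, runs near neutral pH instead. Alcohol 32 carries C12 as a dimethyl acetal, the most labile acetal in the molecule, so it can be opened alone. C3 is oxidised only after the methylene is in place (35), which keeps C4 next to a ketone for as short a time as possible.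

**32 from 31 and 30.** The C4–H and C5–H bonds are cut. Hydrogenation of the E-C4=C5 alkene of allylic alcohol 31 sets C4 on the ring, where one alkene face is buried under the ring and the C3 hydroxyl can hold the catalyst on the other. 31 comes from silyl ether 30 by removal of the one secondary triethylsilyl group.

**30 from 29 (key).** The C3–C4 bond is cut. Cutting here rather than at C5–C6 or C9–C10 puts the ring closure at the one bond whose formation creates functionality the target needs at both ends. Ynal 29 is an open chain in which C6, C7, C8, C10 and C2′ are already fixed. The forward reaction must be regioselective for C4 over C5 and must beat oligomerisation.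

**29 from 27, and 27 from 20 and 25.** The C3 aldehyde is masked as a terminal alkene (one extra carbon), which survives everything before it and is cleaved by OsO4/NaIO4 without touching the alkyne. The O8–C1′ ester bond is cut to alcohol 20 and acid 25. The ester is put on only after C6 is in place, so no carbonyl at C6 ever sits β to an acyloxy leaving group.

**20 from 19, 18 and 17.** The C6–H bond is cut to ynone 18, and the C5–C6 bond to Weinreb amide 17 and a propynyl Grignard reagent. The target needs O6 and O8 anti, which is what an internal hydride delivery from a free O8 hydroxyl gives, so no chiral reductant is needed. The two hydroxyls of diol 19 are then told apart by size: the propargylic O6 is silylated first.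

**17 from 16, and 16 from 14 and 9.** The C7–C8 bond is cut by a syn aldol. Imide 14 brings C6, C7, C11 and C12 (as the dimethyl acetal) and aldehyde 9 brings C8–C10 and C1–C3. The (R)-benzyl auxiliary gives the 7,8-syn pair in the required absolute sense, whatever the β-stereocentre of 9 does.

**9 from 8, 7, 6, 5, 4, 2 and 1.** The C1–C2 bond is cut to Weinreb amide 6 and allylmagnesium bromide. C10 with its methyl and oxygen, C9, C8 and C1 all come from (S)-citramalic acid 1, whose two carboxyl groups are told apart through dioxolanone 2 and lactone 4. The C1 ketone is ketalised on this small fragment, where a difficult ketalisation costs least.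

**14 from 11, 10 and 12; 25 from 24, 23 and 21.** The imide is made from methyl 4,4-dimethoxybutanoate 10 and oxazolidinone 12. The side-chain acid comes from bromohydrin acid 21, which already holds the C2′ configuration. No bond to C2′ is touched on the way to 25.

## Roads not taken

**Alternative 1:** The C9–C10 bond and the O–C10 bond would be made together. A copper carbenoid at C10 is trapped by a ring ether oxygen and the oxonium ylide shifts [2,3] onto a vinyl group, giving the oxygen-bridged tetrahydrofuranone A1.
- Merits: the bridged core and the quaternary C10 arise in one catalytic step. The medium ring comes from ring expansion, not end-to-end closure, so no high dilution is needed. In ring construction this is the stronger plan.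
- Weak points for this target: C10 is set by the geometry of the rearrangement and not bought. A1 holds C2 as CH2, so a dehydrogenation to the furanone is still owed. A1 has a Z-C7=C8 alkene, so C7–H and C8–O both hang on one facial selectivity on a medium ring. The rearrangement substrate itself needs a quaternary C7 on a substituted tetrahydropyran.
- Comparison: the chosen plan gives up the elegant ring expansion. In return it fixes C7, C8 and C10 by an auxiliary aldol and the chiral pool before the ring exists.

**Alternative 2:** The C2–C3 bond would be made last. A C10 acetyl enolate (LiHMDS) attacks the carbonyl C3 of a nine-membered lactone, and acid dehydrates the hemiketal to the target acetonide A2.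
- Merits: the key step ends one deprotection from the target, and C4 can be set in a chain as the α-centre of an acid. In end-game length and in the control of C4 it is better than the chosen plan, which needs seven steps after ring closure and sets C4 on the ring.
- Weak points: the nine-membered lactone must be closed onto the tertiary C10 hydroxyl, a medium-ring esterification of a hindered alcohol. The condensation then puts a strong amide base on a compound that already holds the methylene lactone, an epimerisable C4–H next to the lactone carbonyl and the C8 ester.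
- Comparison: its two hardest steps fall on the most advanced material. The chosen plan closes its ring under neutral catalysis and makes both sensitive rings with acid.

**Alternative 3:** The C8–C9 bond would form and C1–C6 break in an anionic oxy-Cope shift (KHMDS, 18-crown-6) that expands a six-membered ring. Hydroxylation of the enolate at C10 gives the α-hydroxy ketone A3.
- Merits: the ten-membered ring comes from a six-membered one without dilution, with E geometry from a chair, and the C1/C3 vinylogous ester is already in place. As a ring-forming event it is more reliable than a ten-membered nickel closure.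
- Weak points: C10 is created by hydroxylating a medium-ring enolate, with the face decided by ring conformation. A3 has a C6=C7 alkene, so O6 and H7 must still be added with regio- and facial control. C8 derives from an enol ether geometry.
- Comparison: the chosen plan accepts a harder ring closure. In return C6, C7, C8 and C10 are settled by open-chain chemistry, and only C4 is left to the ring.

Key step: step 20

## Route

Assumption: the nickelacycle is taken to form with the ring chain on the alkene face opposite the C6 silyloxy group, which gives the (3S)-carbinol 30. The C3 epimer would be hydrogenated from the same open face and carried on unchanged, since C3 becomes a carbonyl in step 25.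

Step 1
Reactants: 1 (S)-citramalic acid
Product: 2 2-[(4S)-2,2,4-trimethyl-5-oxo-1,3-dioxolan-4-yl]acetic acid
Conditions: Me2C(OMe)2, TsOH·H2O (cat.), acetone, rt
Reagents that add atoms: 2,2-dimethoxypropane, COC(C)(C)OC
Why: Acetonide formation ties the α-hydroxy acid into a dioxolanone and leaves the β-carboxyl (C8) free, which differentiates the two carboxyl groups; C10 is untouched.

Step 2
Reactants: 2 2-[(4S)-2,2,4-trimethyl-5-oxo-1,3-dioxolan-4-yl]acetic acid
Product: 4 (3S)-3-hydroxy-3-methyloxolan-2-one, via hydroxyethyl dioxolanone 3 (not isolated)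
Conditions: BH3·SMe2, THF, 0 °C to rt; MeOH; then TsOH·H2O (cat.), CH2Cl2, rt
Reagents that add atoms: none
Why: Borane reduces the free carboxylic acid much faster than the dioxolanone, and the primary alcohol then translactonises onto the activated carbonyl with loss of acetone; this is the known malic acid sequence applied to citramalic acid.

Step 3
Reactants: 4 (3S)-3-hydroxy-3-methyloxolan-2-one
Product: 5 (2S)-2,4-dihydroxy-N-methoxy-N,2-dimethylbutanamide
Conditions: MeNHOMe·HCl, AlMe3, CH2Cl2, 0 °C to rt; crude product used at once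
Reagents that add atoms: N,O-dimethylhydroxylamine hydrochloride, CNOC.Cl
Why: Aluminium amide aminolysis opens the lactone to the Weinreb amide; the γ-hydroxy amide can relactonise, so it is silylated without storage.

Step 4
Reactants: 5 (2S)-2,4-dihydroxy-N-methoxy-N,2-dimethylbutanamide
Product: 6 (2S)-N-methoxy-N,2-dimethyl-2,4-bis(triethylsilyloxy)butanamide
Conditions: TESOTf, 2,6-lutidine, CH2Cl2, −78 to 0 °C
Reagents that add atoms: triethylsilyl trifluoromethanesulfonate, CC[Si](CC)(CC)OS(=O)(=O)C(F)(F)F
Why: The silyl triflate silylates the primary and the tertiary hydroxyl in one operation; the primary ether is later oxidised directly and the tertiary one guards O10 to the end.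

Step 5
Reactants: 6 (2S)-N-methoxy-N,2-dimethyl-2,4-bis(triethylsilyloxy)butanamide
Product: 7 (5S)-5-methyl-5,7-bis(triethylsilyloxy)hept-1-en-4-one
Conditions: allylMgBr, THF, −78 °C; AcOH quench at −78 °C
Reagents that add atoms: allylmagnesium bromide, C=CC[Mg]Br
Why: Grignard addition to the Weinreb amide stops at the chelated tetrahedral intermediate and gives the β,γ-unsaturated ketone (C1–C3 plus one carbon); the cold acidic quench keeps the double bond out of conjugation.

Step 6
Reactants: 7 (5S)-5-methyl-5,7-bis(triethylsilyloxy)hept-1-en-4-one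
Product: 8 2-[(2S)-2,4-bis(triethylsilyloxy)butan-2-yl]-2-(prop-2-en-1-yl)-1,3-dioxolane
Conditions: (TMSOCH2)2, TMSOTf (cat.), CH2Cl2, −78 to −20 °C; pyridine quench
Reagents that add atoms: 1,2-bis(trimethylsilyloxy)ethane, C[Si](C)(C)OCCO[Si](C)(C)C
Why: Noyori ketalisation under aprotic conditions at low temperature is the method of choice for β,γ-unsaturated and hindered ketones, and the silyl ethers are not exposed to protic acid.

Step 7
Reactants: 8 2-[(2S)-2,4-bis(triethylsilyloxy)butan-2-yl]-2-(prop-2-en-1-yl)-1,3-dioxolane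
Product: 9 (3S)-3-[2-(prop-2-en-1-yl)-1,3-dioxolan-2-yl]-3-(triethylsilyloxy)butanal
Conditions: (COCl)2, DMSO, CH2Cl2, −78 to −30 °C; Et3N, to 0 °C
Reagents that add atoms: none
Why: Under Swern conditions a primary triethylsilyl ether is cleaved and oxidised directly to the aldehyde while the tertiary silyl ether stays, which saves a deprotection.

Step 8
Reactants: 10 methyl 4,4-dimethoxybutanoate
Product: 11 lithium 4,4-dimethoxybutanoate
Conditions: LiOH·H2O, THF/H2O, rt; evaporated to dryness
Reagents that add atoms: lithium hydroxide, [Li+].[OH-]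
Why: Saponification; the acid is kept as its salt because the free acid would cyclise onto the acetal.

Step 9
Reactants: 11 lithium 4,4-dimethoxybutanoate; 12 (4R)-4-benzyl-1,3-oxazolidin-2-one
Product: 14 (4R)-4-benzyl-3-(4,4-dimethoxybutanoyl)-1,3-oxazolidin-2-one, via mixed pivalic anhydride 13 (not isolated)
Conditions: PivCl, Et3N, THF, −20 °C; then 12, LiCl, to rt
Reagents that add atoms: none
Why: N-acylation of the oxazolidinone through the mixed pivalic anhydride with LiCl and amine base avoids strong base and free acid, so the acetal is safe.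

Step 10
Reactants: 14 (4R)-4-benzyl-3-(4,4-dimethoxybutanoyl)-1,3-oxazolidin-2-one; 9 (3S)-3-[2-(prop-2-en-1-yl)-1,3-dioxolan-2-yl]-3-(triethylsilyloxy)butanal
Product: 16 (4R)-4-benzyl-3-[(2R,3S,5S)-2-(2,2-dimethoxyethyl)-3-hydroxy-5-[2-(prop-2-en-1-yl)-1,3-dioxolan-2-yl]-5-(triethylsilyloxy)hexanoyl]-1,3-oxazolidin-2-one, via Z-boron enolate 15 (not isolated)
Conditions: Bu2BOTf, i-Pr2NEt, CH2Cl2, 0 °C; 9, −78 to 0 °C; pH 7 buffer, MeOH, H2O2, 0 °C
Reagents that add atoms: none
Why: Evans syn aldol: the Z-boron enolate reacts through a closed chair transition state, and the benzyl group of the (R)-auxiliary shields one enolate face, which sets C7 and C8 syn in the required absolute sense. Reagent control overrides the remote C10 centre, and the triflate is consumed in enolisation before the acetals see it.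

Step 11
Reactants: 16 the aldol adduct
Product: 17 (2R,3S,5S)-2-(2,2-dimethoxyethyl)-3-hydroxy-N-methoxy-N-methyl-5-[2-(prop-2-en-1-yl)-1,3-dioxolan-2-yl]-5-(triethylsilyloxy)hexanamide
Conditions: MeNHOMe·HCl, AlMe3, THF, −20 to 0 °C
Reagents that add atoms: N,O-dimethylhydroxylamine hydrochloride, CNOC.Cl
Why: Transamination of syn-aldol imides with the aluminium amide is assisted by the free β-hydroxyl and releases the auxiliary without epimerising C7.

Step 12
Reactants: 17 the β-hydroxy Weinreb amide
Product: 18 (5R,6S,8S)-5-(2,2-dimethoxyethyl)-6-hydroxy-8-[2-(prop-2-en-1-yl)-1,3-dioxolan-2-yl]-8-(triethylsilyloxy)non-2-yn-4-one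
Conditions: CH3C≡CMgBr (excess), THF, −20 to 0 °C; NH4Cl (aq.)
Reagents that add atoms: 1-propynylmagnesium bromide, CC#C[Mg]Br
Why: The first equivalent deprotonates the hydroxyl and a further one adds to the Weinreb amide; the chelate prevents over-addition, and C4, C5 and C15 are installed as the alkyne.

Step 13
Reactants: 18 the β-hydroxy ynone
Product: 19 (4R,5R,6S,8S)-5-(2,2-dimethoxyethyl)-8-[2-(prop-2-en-1-yl)-1,3-dioxolan-2-yl]-8-(triethylsilyloxy)non-2-yne-4,6-diol
Conditions: Me4NBH(OAc)3, MeCN/AcOH, −30 °C
Reagents that add atoms: none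
Why: Evans–Saksena reduction: the acetoxyborohydride exchanges onto the O8 hydroxyl and delivers hydride internally through a chair, which gives the 1,3-anti diol and so sets C6. The reagent neither hydroborates the terminal alkene nor reduces the alkyne.

Step 14
Reactants: 19 the anti-diol
Product: 20 (2S,4S,5R,6R)-6-(tert-butyldimethylsilyloxy)-5-(2,2-dimethoxyethyl)-2-[2-(prop-2-en-1-yl)-1,3-dioxolan-2-yl]-2-(triethylsilyloxy)non-7-yn-4-ol
Conditions: TBSCl (1.05 equiv), imidazole, DMF, 0 °C
Reagents that add atoms: tert-butyldimethylsilyl chloride, CC(C)(C)[Si](C)(C)Cl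
Why: Regioselective silylation: the propargylic O6 hydroxyl has the slim alkyne as neighbour, while O8 sits between the branched C7 and a neopentyl-type CH2, so the bulky chloride should take O6. A silyl chloride is used because silyl triflates with pyridine bases cleave dimethyl acetals.

Step 15
Reactants: 21 (2R)-3-bromo-2-hydroxy-2-methylpropanoic acid
Product: 23 (2S)-2,3-dihydroxy-2-methylpropanoic acid, via sodium (2S)-2-methyloxirane-2-carboxylate 22 (not isolated)
Conditions: NaOH (aq.), 0 to 60 °C; HCl to pH 2; evaporation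
Reagents that add atoms: sodium hydroxide, [Na+].[OH-]
Why: The bromohydrin closes to the glycidate, and hydroxide opens it at the primary carbon; no bond to the quaternary centre is broken, so its configuration is kept (the descriptor changes from R to S only through priorities).

Step 16
Reactants: 23 (2S)-2,3-dihydroxy-2-methylpropanoic acid
Product: 24 methyl (4S)-2,2,4-trimethyl-1,3-dioxolane-4-carboxylate
Conditions: MeOH, Me2C(OMe)2, TsOH·H2O (cat.), rt to 40 °C
Reagents that add atoms: methanol, CO; 2,2-dimethoxypropane, COC(C)(C)OC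
Why: Fischer esterification and acetonide formation in one pot, with the dimethoxypropane taking up the water; esterifying first keeps the acid from forming a dioxolanone.

Step 17
Reactants: 24 methyl (4S)-2,2,4-trimethyl-1,3-dioxolane-4-carboxylate
Product: 25 (4S)-2,2,4-trimethyl-1,3-dioxolane-4-carboxylic acid
Conditions: LiOH, THF/H2O, 0 °C to rt; HCl to pH 3 at 0 °C
Reagents that add atoms: lithium hydroxide, [Li+].[OH-]
Why: Saponification; the quaternary α-carbon cannot epimerise, and cold, brief acidification spares the acetonide.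

Step 18
Reactants: 20 the C6 silyl ether alcohol; 25 (4S)-2,2,4-trimethyl-1,3-dioxolane-4-carboxylic acid
Product: 27 (2S,4S,5R,6R)-6-(tert-butyldimethylsilyloxy)-5-(2,2-dimethoxyethyl)-2-[2-(prop-2-en-1-yl)-1,3-dioxolan-2-yl]-2-(triethylsilyloxy)non-7-yn-4-yl (4S)-2,2,4-trimethyl-1,3-dioxolane-4-carboxylate, via mixed trichlorobenzoic anhydride 26 (not isolated)
Conditions: 2,4,6-Cl3C6H2COCl, Et3N, THF, rt; then 20, DMAP, toluene, rt to 40 °C
Reagents that add atoms: none
Why: Yamaguchi esterification is the standard answer to a hindered secondary alcohol and an α-quaternary acid; DMAP attacks the aliphatic carbonyl of the mixed anhydride.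

Step 19
Reactants: 27 the alkene ester
Product: 29 (2S,4S,5R,6R)-6-(tert-butyldimethylsilyloxy)-5-(2,2-dimethoxyethyl)-2-[2-(2-oxoethyl)-1,3-dioxolan-2-yl]-2-(triethylsilyloxy)non-7-yn-4-yl (4S)-2,2,4-trimethyl-1,3-dioxolane-4-carboxylate, via vicinal diol 28 (not isolated)
Conditions: OsO4 (cat.), NaIO4, 2,6-lutidine, dioxane/H2O, rt
Reagents that add atoms: osmium tetroxide, O=[Os](=O)(=O)=O; sodium periodate, [Na+].[O-]I(=O)(=O)=O
Why: Lemieux–Johnson cleavage: OsO4 dihydroxylates the terminal alkene far faster than the internal alkyne, and periodate cleaves the diol to the C3 aldehyde; lutidine keeps the medium from turning acidic.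

Step 20
Reactants: 29 the ynal
Product: 30 (3S,4E,6S,7R,8S,10S)-6-(tert-butyldimethylsilyloxy)-7-(2,2-dimethoxyethyl)-1,1-(ethylenedioxy)-4,10-dimethyl-3,10-bis(triethylsilyloxy)cyclodec-4-en-8-yl (4S)-2,2,4-trimethyl-1,3-dioxolane-4-carboxylate (germacrane numbering)
Conditions: Ni(cod)2 (cat.), IMes·HCl (cat.), KOt-Bu (cat.), Et3SiH, THF, rt; slow addition of 29, high dilution
Reagents that add atoms: triethylsilane, CC[SiH](CC)CC
Why: Zerovalent nickel carrying the small carbene 1,3-dimesitylimidazol-2-ylidene binds the C4≡C5 alkyne and the C3 aldehyde and couples them oxidatively to an oxanickelacyclopentene that already holds the C3–C4 bond; σ-bond metathesis of Ni–O with Et3SiH gives the silyl ether and a vinyl nickel hydride, and reductive elimination puts H on C5 cis to C3, hence the E ring alkene. The closest known reaction type is the nickel–carbene–silane reductive macrocyclisation of ynals, which closes in the endocyclic mode with small carbene ligands. The ring closes in the 10-endo mode, with both alkyne carbons inside the ten-membered ring. Regioselectivity for C4 over C5 is needed and is secured twice: the small ligand lets the aldehyde bond to the alkyne carbon with the smaller substituent, and that carbon bears only methyl while C5 carries the branched silyloxy carbon C6. Ring closure must also beat oligomerisation and direct hydrosilylation of the aldehyde, which slow addition at high dilution and the chain bent by the quaternary C10 and the C1 ketal should favour. The new stereocentre C3 is set by the tether: C6–H eclipses the forming alkene toward the C15 methyl to avoid allylic 1,3-strain, so the chain lies on the face opposite the C6 silyloxy group, and with O3 held in the plane of the nickelacycle C2 must follow the chain, which gives 3S. Esters, acetals and silyl ethers are spectators under these neutral conditions.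

Step 21
Reactants: 30 the macrocyclic silyl ether
Product: 31 (3S,4E,6S,7R,8S,10S)-6-(tert-butyldimethylsilyloxy)-7-(2,2-dimethoxyethyl)-1,1-(ethylenedioxy)-3-hydroxy-4,10-dimethyl-10-(triethylsilyloxy)cyclodec-4-en-8-yl (4S)-2,2,4-trimethyl-1,3-dioxolane-4-carboxylate
Conditions: HF·pyridine, pyridine, THF, 0 °C
Reagents that add atoms: none
Why: Buffered fluoride removes a secondary allylic triethylsilyl ether well before a tertiary triethylsilyl or a hindered secondary tert-butyldimethylsilyl ether, and the acetals tolerate the pyridine-buffered reagent; loss of the C10 silyl group as well would not harm later steps.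

Step 22
Reactants: 31 the allylic alcohol
Product: 32 (3S,4S,6S,7R,8S,10S)-6-(tert-butyldimethylsilyloxy)-7-(2,2-dimethoxyethyl)-1,1-(ethylenedioxy)-3-hydroxy-4,10-dimethyl-10-(triethylsilyloxy)cyclodecan-8-yl (4S)-2,2,4-trimethyl-1,3-dioxolane-4-carboxylate
Conditions: H2 (1 atm), [Ir(cod)(PCy3)(py)]PF6 (cat.), CH2Cl2, 0 °C to rt
Reagents that add atoms: none
Why: Hydroxyl-directed homogeneous hydrogenation: the cationic iridium binds the C3 hydroxyl and the alkene and adds H2 to C4 and C5 from the face on which the hydroxyl lies. That is also the only open face, because allylic 1,3-strain between C6–H and the C15 methyl keeps the ring chain on the other one, and hydrogen delivered there gives 4S.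

Step 23
Reactants: 32 the saturated alcohol
Product: 33 (3S,4S,6S,7R,8S,10S)-6-(tert-butyldimethylsilyloxy)-1,1-(ethylenedioxy)-3-hydroxy-4,10-dimethyl-7-(2-oxoethyl)-10-(triethylsilyloxy)cyclodecan-8-yl (4S)-2,2,4-trimethyl-1,3-dioxolane-4-carboxylate
Conditions: PPTS (cat.), acetone/H2O, 40 °C
Reagents that add atoms: water, O
Why: Chemoselective acetal hydrolysis: an aldehyde dimethyl acetal exchanges far faster than the hindered, α-oxygenated ketone dioxolane or the silyl ethers, and acetone as solvent holds the side-chain acetonide in place.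

Step 24
Reactants: 33 the C12 aldehyde
Product: 34 (3S,4S,6S,7R,8S,10S)-6-(tert-butyldimethylsilyloxy)-1,1-(ethylenedioxy)-3-hydroxy-4,10-dimethyl-7-(3-oxoprop-1-en-2-yl)-10-(triethylsilyloxy)cyclodecan-8-yl (4S)-2,2,4-trimethyl-1,3-dioxolane-4-carboxylate
Conditions: HCHO (aq.), pyrrolidine (cat.), EtCO2H (cat.), i-PrOH, 45 °C
Reagents that add atoms: formaldehyde, C=O
Why: Amine-catalysed α-methylenation (Mannich condensation and elimination through the enamine) turns RCH2CHO into the 2-substituted acrolein under near-neutral conditions and installs C13 without any enolate.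

Step 25
Reactants: 34 the enal alcohol
Product: 35 (4S,6S,7R,8S,10S)-6-(tert-butyldimethylsilyloxy)-1,1-(ethylenedioxy)-4,10-dimethyl-3-oxo-7-(3-oxoprop-1-en-2-yl)-10-(triethylsilyloxy)cyclodecan-8-yl (4S)-2,2,4-trimethyl-1,3-dioxolane-4-carboxylate
Conditions: Dess–Martin periodinane, NaHCO3, CH2Cl2, 0 °C to rt
Reagents that add atoms: none
Why: Dess–Martin oxidation of the secondary C3 alcohol under buffered, non-enolising conditions keeps the adjacent C4 centre intact and leaves the enal alone.

Step 26
Reactants: 35 the keto enal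
Product: 36 2-[(4S,6S,7R,8S,10S)-6-(tert-butyldimethylsilyloxy)-1,1-(ethylenedioxy)-4,10-dimethyl-3-oxo-10-(triethylsilyloxy)-8-{[(4S)-2,2,4-trimethyl-1,3-dioxolane-4-carbonyl]oxy}cyclodecan-7-yl]prop-2-enoic acid
Conditions: NaClO2, NaH2PO4, 2-methyl-2-butene, t-BuOH/H2O, 0 °C to rt
Reagents that add atoms: sodium chlorite, [Na+].[O-]Cl=O
Why: Pinnick oxidation converts the α-substituted acrolein into the acrylic acid at pH 3–4 without touching the ketone, the alkene or the acetals; the alkene scavenger removes hypochlorite.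

Step 27
Reactants: 36 the keto acid
Product: 38 (4S,6S,7S,8S,10S)-3,10-epoxy-1-oxogermacra-2,11(13)-dien-12,6-olid-8-yl (2S)-2,3-dihydroxy-2-methylpropanoate (CNP0263764.3), via furanone hydroxy acid 37 (not isolated)
Conditions: HF (48% aq.), MeCN, 0 °C to rt
Reagents that add atoms: water, O
Why: Acid-mediated global unveiling: loss of the C10 silyl group frees the hydroxyl, the β-keto ketal hydrolyses through its enol, and the α′-hydroxy-1,3-diketone cyclodehydrates to the 3(2H)-furanone. Loss of the C6 silyl group lets the γ-hydroxy acrylic acid close to the cis-fused methylene lactone, and the acetonide is hydrolysed last. No new stereocentre is formed.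

## Compound list

1 | (S)-citramalic acid, (2S)-2-hydroxy-2-methylbutanedioic acid | OC(=O)[C@](C)(CC(=O)O)O | starting material
2 | 2-[(4S)-2,2,4-trimethyl-5-oxo-1,3-dioxolan-4-yl]acetic acid | CC1(C)OC(=O)[C@](C)(CC(=O)O)O1 | intermediate
3 | (5S)-5-(2-hydroxyethyl)-2,2,5-trimethyl-1,3-dioxolan-4-one | CC1(C)OC(=O)[C@](C)(CCO)O1 | intermediate
4 | (3S)-3-hydroxy-3-methyloxolan-2-one | O=C1OCC[C@]1(C)O | intermediate
5 | (2S)-2,4-dihydroxy-N-methoxy-N,2-dimethylbutanamide | CON(C)C(=O)[C@](C)(CCO)O | intermediate
6 | (2S)-N-methoxy-N,2-dimethyl-2,4-bis(triethylsilyloxy)butanamide | CON(C)C(=O)[C@](C)(CCO[Si](CC)(CC)CC)O[Si](CC)(CC)CC | intermediate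
7 | (5S)-5-methyl-5,7-bis(triethylsilyloxy)hept-1-en-4-one | C=CCC(=O)[C@](C)(CCO[Si](CC)(CC)CC)O[Si](CC)(CC)CC | intermediate
8 | 2-[(2S)-2,4-bis(triethylsilyloxy)butan-2-yl]-2-(prop-2-en-1-yl)-1,3-dioxolane | C=CCC1(OCCO1)[C@](C)(CCO[Si](CC)(CC)CC)O[Si](CC)(CC)CC | intermediate
9 | (3S)-3-[2-(prop-2-en-1-yl)-1,3-dioxolan-2-yl]-3-(triethylsilyloxy)butanal | C=CCC1(OCCO1)[C@](C)(CC=O)O[Si](CC)(CC)CC | intermediate
10 | methyl 4,4-dimethoxybutanoate | COC(OC)CCC(=O)OC | starting material
11 | lithium 4,4-dimethoxybutanoate | COC(OC)CCC(=O)[O-].[Li+] | intermediate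
12 | (4R)-4-benzyl-1,3-oxazolidin-2-one | O=C1N[C@H](Cc2ccccc2)CO1 | starting material
13 | 4,4-dimethoxybutanoic pivalic anhydride | COC(OC)CCC(=O)OC(=O)C(C)(C)C | intermediate
14 | (4R)-4-benzyl-3-(4,4-dimethoxybutanoyl)-1,3-oxazolidin-2-one | COC(OC)CCC(=O)N1[C@H](Cc2ccccc2)COC1=O | intermediate
15 | (Z)-dibutylboron enolate of 14 | CCCCB(CCCC)O/C(=C\CC(OC)OC)N1[C@H](Cc2ccccc2)COC1=O | intermediate
16 | (4R)-4-benzyl-3-[(2R,3S,5S)-2-(2,2-dimethoxyethyl)-3-hydroxy-5-[2-(prop-2-en-1-yl)-1,3-dioxolan-2-yl]-5-(triethylsilyloxy)hexanoyl]-1,3-oxazolidin-2-one | O=C(N1[C@H](Cc2ccccc2)COC1=O)[C@H](CC(OC)OC)[C@@H](O)C[C@](C)(O[Si](CC)(CC)CC)C3(CC=C)OCCO3 | intermediate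
17 | (2R,3S,5S)-2-(2,2-dimethoxyethyl)-3-hydroxy-N-methoxy-N-methyl-5-[2-(prop-2-en-1-yl)-1,3-dioxolan-2-yl]-5-(triethylsilyloxy)hexanamide | CON(C)C(=O)[C@H](CC(OC)OC)[C@@H](O)C[C@](C)(O[Si](CC)(CC)CC)C1(CC=C)OCCO1 | intermediate
18 | (5R,6S,8S)-5-(2,2-dimethoxyethyl)-6-hydroxy-8-[2-(prop-2-en-1-yl)-1,3-dioxolan-2-yl]-8-(triethylsilyloxy)non-2-yn-4-one | CC#CC(=O)[C@H](CC(OC)OC)[C@@H](O)C[C@](C)(O[Si](CC)(CC)CC)C1(CC=C)OCCO1 | intermediate
19 | (4R,5R,6S,8S)-5-(2,2-dimethoxyethyl)-8-[2-(prop-2-en-1-yl)-1,3-dioxolan-2-yl]-8-(triethylsilyloxy)non-2-yne-4,6-diol | CC#C[C@H](O)[C@H](CC(OC)OC)[C@@H](O)C[C@](C)(O[Si](CC)(CC)CC)C1(CC=C)OCCO1 | intermediate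
20 | (2S,4S,5R,6R)-6-(tert-butyldimethylsilyloxy)-5-(2,2-dimethoxyethyl)-2-[2-(prop-2-en-1-yl)-1,3-dioxolan-2-yl]-2-(triethylsilyloxy)non-7-yn-4-ol | CC#C[C@H](O[Si](C)(C)C(C)(C)C)[C@H](CC(OC)OC)[C@@H](O)C[C@](C)(O[Si](CC)(CC)CC)C1(CC=C)OCCO1 | intermediate
21 | (2R)-3-bromo-2-hydroxy-2-methylpropanoic acid | OC(=O)[C@@](C)(O)CBr | starting material
22 | sodium (2S)-2-methyloxirane-2-carboxylate | [O-]C(=O)[C@@]1(C)OC1.[Na+] | intermediate
23 | (2S)-2,3-dihydroxy-2-methylpropanoic acid | OC(=O)[C@@](C)(O)CO | intermediate
24 | methyl (4S)-2,2,4-trimethyl-1,3-dioxolane-4-carboxylate | COC(=O)[C@@]1(C)OC(C)(C)OC1 | intermediate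
25 | (4S)-2,2,4-trimethyl-1,3-dioxolane-4-carboxylic acid | OC(=O)[C@@]1(C)OC(C)(C)OC1 | intermediate
26 | (4S)-2,2,4-trimethyl-1,3-dioxolane-4-carboxylic 2,4,6-trichlorobenzoic anhydride | O=C(OC(=O)c1c(Cl)cc(Cl)cc1Cl)[C@@]2(C)OC(C)(C)OC2 | intermediate
27 | (2S,4S,5R,6R)-6-(tert-butyldimethylsilyloxy)-5-(2,2-dimethoxyethyl)-2-[2-(prop-2-en-1-yl)-1,3-dioxolan-2-yl]-2-(triethylsilyloxy)non-7-yn-4-yl (4S)-2,2,4-trimethyl-1,3-dioxolane-4-carboxylate | CC#C[C@H](O[Si](C)(C)C(C)(C)C)[C@H](CC(OC)OC)[C@@H](OC(=O)[C@@]2(C)OC(C)(C)OC2)C[C@](C)(O[Si](CC)(CC)CC)C1(CC=C)OCCO1 | intermediate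
28 | vicinal diol of 27 (2,3-dihydroxypropyl group on the dioxolane, both epimers) | CC#C[C@H](O[Si](C)(C)C(C)(C)C)[C@H](CC(OC)OC)[C@@H](OC(=O)[C@@]2(C)OC(C)(C)OC2)C[C@](C)(O[Si](CC)(CC)CC)C1(CC(O)CO)OCCO1 | intermediate
29 | ynal: (2S,4S,5R,6R)-6-(tert-butyldimethylsilyloxy)-5-(2,2-dimethoxyethyl)-2-[2-(2-oxoethyl)-1,3-dioxolan-2-yl]-2-(triethylsilyloxy)non-7-yn-4-yl (4S)-2,2,4-trimethyl-1,3-dioxolane-4-carboxylate | CC#C[C@H](O[Si](C)(C)C(C)(C)C)[C@H](CC(OC)OC)[C@@H](OC(=O)[C@@]2(C)OC(C)(C)OC2)C[C@](C)(O[Si](CC)(CC)CC)C1(CC=O)OCCO1 | intermediate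
30 | (3S,4E,6S,7R,8S,10S)-6-(tert-butyldimethylsilyloxy)-7-(2,2-dimethoxyethyl)-1,1-(ethylenedioxy)-4,10-dimethyl-3,10-bis(triethylsilyloxy)cyclodec-4-en-8-yl (4S)-2,2,4-trimethyl-1,3-dioxolane-4-carboxylate | C/C1=C\[C@H](O[Si](C)(C)C(C)(C)C)[C@H](CC(OC)OC)[C@@H](OC(=O)[C@@]2(C)OC(C)(C)OC2)C[C@](C)(O[Si](CC)(CC)CC)C3(OCCO3)C[C@@H]1O[Si](CC)(CC)CC | intermediate
31 | (3S,4E,6S,7R,8S,10S)-3-hydroxy analogue of 30 (C3 OH, C10 triethylsilyl ether kept) | C/C1=C\[C@H](O[Si](C)(C)C(C)(C)C)[C@H](CC(OC)OC)[C@@H](OC(=O)[C@@]2(C)OC(C)(C)OC2)C[C@](C)(O[Si](CC)(CC)CC)C3(OCCO3)C[C@@H]1O | intermediate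
32 | (3S,4S,6S,7R,8S,10S)-6-(tert-butyldimethylsilyloxy)-7-(2,2-dimethoxyethyl)-1,1-(ethylenedioxy)-3-hydroxy-4,10-dimethyl-10-(triethylsilyloxy)cyclodecan-8-yl (4S)-2,2,4-trimethyl-1,3-dioxolane-4-carboxylate | C[C@H]1C[C@H](O[Si](C)(C)C(C)(C)C)[C@H](CC(OC)OC)[C@@H](OC(=O)[C@@]2(C)OC(C)(C)OC2)C[C@](C)(O[Si](CC)(CC)CC)C3(OCCO3)C[C@@H]1O | intermediate
33 | C12 aldehyde: 7-(2-oxoethyl) analogue of 32 | C[C@H]1C[C@H](O[Si](C)(C)C(C)(C)C)[C@H](CC=O)[C@@H](OC(=O)[C@@]2(C)OC(C)(C)OC2)C[C@](C)(O[Si](CC)(CC)CC)C3(OCCO3)C[C@@H]1O | intermediate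
34 | enal: 7-(3-oxoprop-1-en-2-yl) analogue of 32 | C[C@H]1C[C@H](O[Si](C)(C)C(C)(C)C)[C@H](C(=C)C=O)[C@@H](OC(=O)[C@@]2(C)OC(C)(C)OC2)C[C@](C)(O[Si](CC)(CC)CC)C3(OCCO3)C[C@@H]1O | intermediate
35 | keto enal: (4S,6S,7R,8S,10S)-3-oxo analogue of 34 | C[C@H]1C[C@H](O[Si](C)(C)C(C)(C)C)[C@H](C(=C)C=O)[C@@H](OC(=O)[C@@]2(C)OC(C)(C)OC2)C[C@](C)(O[Si](CC)(CC)CC)C3(OCCO3)CC1=O | intermediate
36 | keto acid: 2-[(4S,6S,7R,8S,10S)-6-(tert-butyldimethylsilyloxy)-1,1-(ethylenedioxy)-4,10-dimethyl-3-oxo-10-(triethylsilyloxy)-8-{[(4S)-2,2,4-trimethyl-1,3-dioxolane-4-carbonyl]oxy}cyclodecan-7-yl]prop-2-enoic acid | C[C@H]1C[C@H](O[Si](C)(C)C(C)(C)C)[C@H](C(=C)C(=O)O)[C@@H](OC(=O)[C@@]2(C)OC(C)(C)OC2)C[C@](C)(O[Si](CC)(CC)CC)C3(OCCO3)CC1=O | intermediate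
37 | furanone hydroxy acid: 2-[(4S,6S,7S,8S,10S)-8-{[(2S)-2,3-dihydroxy-2-methylpropanoyl]oxy}-3,10-epoxy-6-hydroxy-1-oxogermacr-2-en-7-yl]prop-2-enoic acid | O[C@H]1C[C@H](C)C2=CC(=O)[C@](C)(C[C@H](OC(=O)[C@@](C)(O)CO)[C@H]1C(=C)C(=O)O)O2 | intermediate
38 | CNP0263764.3: (4S,6S,7S,8S,10S)-3,10-epoxy-1-oxogermacra-2,11(13)-dien-12,6-olid-8-yl (2S)-2,3-dihydroxy-2-methylpropanoate | C=C1C(=O)O[C@H]2C[C@H](C)C3=CC(=O)[C@](C)(C[C@H](OC(=O)[C@@](C)(O)CO)[C@@H]12)O3 | target

## Step count and least certain steps

Total: 27 steps. Longest linear sequence: 22 steps (steps 1–7, 10–14 and 18–27, from (S)-citramalic acid).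

**Step 20 (key step).** A ten-membered E-cycloalkene is at the small end of what this closure has been used for. The likely failure is a strained oxidative cyclisation that loses to intermolecular coupling, to direct hydrosilylation of the aldehyde or to closure at C5. Formation of the C3 epimer is less serious, since C3 is oxidised later.

Fallback, from 29 to 31: the same bond is closed by a Nozaki–Hiyama–Kishi reaction. NaBH4 reduces 29 to the primary alcohol F1. Cp2Zr(H)Cl then adds to the alkyne with zirconium on the less hindered, methyl-bearing C4, and iodine gives the (E)-vinyl iodide alcohol F2. Dess–Martin oxidation gives the iodo aldehyde F3. CrCl2 (divalent chromium) with catalytic NiCl2 in DMSO/THF at high dilution closes C3–C4 and returns the free allylic alcohol 31.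

**Step 22.** Hydrogen could be delivered to the wrong face if the ring does not sit as argued, and the hindered trisubstituted alkene next to the C6 silyloxy group could react slowly. The acidic iridium species could also nick the acetal.

Fallback, from 31 to 35: C4 is set by conjugate reduction instead. Dess–Martin oxidation of 31 gives the macrocyclic enone F4. [(Ph3P)CuH]6 adds hydride to C5, and protonation of the enolate gives the C3 ketone F5; its C4 centre, being α to the ketone, can be equilibrated with mild base. PPTS in wet acetone gives the keto aldehyde F6, and the methylenation of step 24 then gives 35.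

**Step 14.** Silylation might not discriminate well enough between O6 and O8, or might go twice.

Fallback, from 17 to 20: the two oxygens are told apart before C6 exists. TESCl and imidazole give the O8 triethylsilyl Weinreb amide F7. Propynylmagnesium bromide gives the ynone F8. Transfer hydrogenation with RuCl[(R,R)-TsDPEN](p-cymene) in i-PrOH gives the (R)-propargylic alcohol F9 under catalyst control. TBSCl gives the tris-silyl ether F10, and buffered HF·pyridine removes the secondary triethylsilyl group to return 20.

**Step 6.** Under the Lewis acid the terminal double bond could move into conjugation, the γ-silyloxy oxygen could capture the oxocarbenium ion, or the hindered ketone could simply fail to react.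

Fallback, from 6 to 8: the ketal is made on a substrate without the alkene. The lithium enolate of ethyl acetate adds to 6 to give the β-keto ester F11. This is ketalised under the same reagents, which can now be pushed harder, to the ketal ester F12. DIBAL-H at −78 °C gives the ketal aldehyde F13, and Ph3P=CH2 returns 8.

**Step 27.** Many events share one flask. The cascade could stall at partly unveiled stages, C4 could epimerise through the 1,3-diketone, or the freed O6 could be diverted into a transannular hemiketal with C3.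

Fallback, from 36 to 38: the unveiling is staged. HF·pyridine in THF removes both silyl ethers and the hydroxy acid closes to the keto ketal lactone F14. TsOH in wet acetone then hydrolyses the β-keto ketal and closes the furanone with the acetonide kept, giving the target acetonide F15. Aqueous acetic acid frees the diol to give 38.

## Further compounds

F1 | step 20 | primary alcohol from reduction of 29 | CC#C[C@H](O[Si](C)(C)C(C)(C)C)[C@H](CC(OC)OC)[C@@H](OC(=O)[C@@]2(C)OC(C)(C)OC2)C[C@](C)(O[Si](CC)(CC)CC)C1(CCO)OCCO1
F2 | step 20 | (E)-vinyl iodide alcohol | C/C(I)=C\[C@H](O[Si](C)(C)C(C)(C)C)[C@H](CC(OC)OC)[C@@H](OC(=O)[C@@]2(C)OC(C)(C)OC2)C[C@](C)(O[Si](CC)(CC)CC)C1(CCO)OCCO1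
F3 | step 20 | (E)-vinyl iodide aldehyde | C/C(I)=C\[C@H](O[Si](C)(C)C(C)(C)C)[C@H](CC(OC)OC)[C@@H](OC(=O)[C@@]2(C)OC(C)(C)OC2)C[C@](C)(O[Si](CC)(CC)CC)C1(CC=O)OCCO1
F4 | step 22 | macrocyclic (E)-enone, C3 ketone | C/C1=C\[C@H](O[Si](C)(C)C(C)(C)C)[C@H](CC(OC)OC)[C@@H](OC(=O)[C@@]2(C)OC(C)(C)OC2)C[C@](C)(O[Si](CC)(CC)CC)C3(OCCO3)CC1=O
F5 | step 22 | saturated C3 ketone with C12 dimethyl acetal | C[C@H]1C[C@H](O[Si](C)(C)C(C)(C)C)[C@H](CC(OC)OC)[C@@H](OC(=O)[C@@]2(C)OC(C)(C)OC2)C[C@](C)(O[Si](CC)(CC)CC)C3(OCCO3)CC1=O
F6 | step 22 | keto aldehyde | C[C@H]1C[C@H](O[Si](C)(C)C(C)(C)C)[C@H](CC=O)[C@@H](OC(=O)[C@@]2(C)OC(C)(C)OC2)C[C@](C)(O[Si](CC)(CC)CC)C3(OCCO3)CC1=O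
F7 | step 14 | O8 triethylsilyl Weinreb amide | CON(C)C(=O)[C@H](CC(OC)OC)[C@@H](O[Si](CC)(CC)CC)C[C@](C)(O[Si](CC)(CC)CC)C1(CC=C)OCCO1
F8 | step 14 | O8 triethylsilyl ynone | CC#CC(=O)[C@H](CC(OC)OC)[C@@H](O[Si](CC)(CC)CC)C[C@](C)(O[Si](CC)(CC)CC)C1(CC=C)OCCO1
F9 | step 14 | (R)-propargylic alcohol with O8 triethylsilyl ether | CC#C[C@H](O)[C@H](CC(OC)OC)[C@@H](O[Si](CC)(CC)CC)C[C@](C)(O[Si](CC)(CC)CC)C1(CC=C)OCCO1
F10 | step 14 | tris-silyl ether (O6 TBS, O8 and O10 TES) | CC#C[C@H](O[Si](C)(C)C(C)(C)C)[C@H](CC(OC)OC)[C@@H](O[Si](CC)(CC)CC)C[C@](C)(O[Si](CC)(CC)CC)C1(CC=C)OCCO1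
F11 | step 6 | ethyl (4S)-4-methyl-3-oxo-4,6-bis(triethylsilyloxy)hexanoate | CCOC(=O)CC(=O)[C@](C)(CCO[Si](CC)(CC)CC)O[Si](CC)(CC)CC
F12 | step 6 | ethyl 2-{2-[(2S)-2,4-bis(triethylsilyloxy)butan-2-yl]-1,3-dioxolan-2-yl}acetate | CCOC(=O)CC1(OCCO1)[C@](C)(CCO[Si](CC)(CC)CC)O[Si](CC)(CC)CC
F13 | step 6 | 2-{2-[(2S)-2,4-bis(triethylsilyloxy)butan-2-yl]-1,3-dioxolan-2-yl}acetaldehyde | O=CCC1(OCCO1)[C@](C)(CCO[Si](CC)(CC)CC)O[Si](CC)(CC)CC
F14 | step 27 | keto ketal methylene lactone with free C10 hydroxyl and side-chain acetonide | C=C1C(=O)O[C@H]2C[C@H](C)C(=O)CC3(OCCO3)[C@@](C)(O)C[C@H](OC(=O)[C@@]4(C)OC(C)(C)OC4)[C@@H]12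
F15 | step 27 | acetonide of the target | C=C1C(=O)O[C@H]2C[C@H](C)C3=CC(=O)[C@](C)(C[C@H](OC(=O)[C@@]4(C)OC(C)(C)OC4)[C@@H]12)O3
A1 | alternative 1 | oxygen-bridged tetrahydrofuranone with Z-C7=C8 alkene | C[C@H]1C[C@H](O[Si](C)(C)C(C)(C)C)/C(CC(OC)OC)=C\C[C@]2(C)O[C@H]1CC2=O
A2 | alternative 2 | acetonide of the target | C=C1C(=O)O[C@H]2C[C@H](C)C3=CC(=O)[C@](C)(C[C@H](OC(=O)[C@@]4(C)OC(C)(C)OC4)[C@@H]12)O3
A3 | alternative 3 | ten-membered α-hydroxy ketone with C1/C3 vinylogous ester | C[C@H]1C/C=C(CC(OC)OC)/[C@@H](OCc2ccc(OC)cc2)C[C@](C)(O)C(=O)/C=C1/OCC
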